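**Plan**

1. Retrosynthetic cuts, in order: the five O–isopropyl bonds of a fully protected biflavone; C4–C4a of the apigenin pyranone (acyl–aryl bond), which leaves a (Z)-3-aryloxy-3-arylacrylic acid; the biaryl bond C3'(genkwanin)–C6(apigenin); the vinyl ether C–O bond (phenol + arylpropiolate); the genkwanin pyranone, back to a 2'-hydroxychalcone and its aldol partners.
2. Forward: ring C of the genkwanin unit is closed first (chalcone, I2/DMSO) and its ring B is borylated at C3'. Separately, 4-bromo-3,5-diisopropoxyphenol is added to an arylpropiolate and the ester saponified. Suzuki–Miyaura coupling joins the halves, the apigenin pyranone closes last, and BCl3 removes the isopropyl groups.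
3. Enabling feature: in the apigenin unit O1 lies para to the biaryl carbon C6, which is flanked by the oxygens on C5 and C7. Ring A therefore derives from a mirror-symmetric 4-aryl-3,5-dialkoxyphenol whose two ortho carbons (future C4a and C8) are equivalent, so acylation can only give the 6-linked biflavone.
4. Stereochemistry: the target has no stereocentre. The only stereochemical element on the way is the Z alkene of the acrylic acid, set by anti addition of the phenoxide and consumed in the ring closure.
5. Protecting groups: isopropyl ethers throughout. They are stable to base, palladium and trifluoroacetic anhydride, and BCl3 cleaves them without touching the non-chelated 7-OMe. They also offer no arene C–H to the iridium borylation that places the phenol oxygen para to bromine; that borylation is preferred to a Dakin-type oxidation, which is unreliable when the alkoxy donors are only meta to the carbonyl.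

Key step: step 11

Assumption: the 3'–6 biaryl axis, flanked only by hydroxyl groups in the target, is taken as freely rotating, so no axial configuration is controlled; 1-iodo-4-isopropoxybenzene and 3-bromo-4-isopropoxybenzaldehyde are taken as catalogue compounds.

**Route**

Step 1
Reactants: 1 2-bromoresorcinol
Product: 2 2-bromo-1,3-diisopropoxybenzene
Conditions: 2-bromopropane (3 equiv), K2CO3, DMF, 60 °C
Reagents that add atoms: 2-bromopropane, CC(C)Br
Why: Williamson etherification, in which both phenoxides are alkylated on oxygen in a dipolar aprotic solvent while the aryl C–Br bond is inert.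

Step 2
Reactants: 2 2-bromo-1,3-diisopropoxybenzene
Product: 4 4-bromo-3,5-diisopropoxyphenol, via arylboronic pinacol ester 3 (not isolated)
Conditions: [Ir(OMe)(cod)]2 (1.5 mol %), 4,4'-di-tert-butyl-2,2'-bipyridine (3 mol %), B2pin2 (1.0 equiv), THF, 80 °C; then KHSO5 (as Oxone), acetone/H2O, rt
Reagents that add atoms: bis(pinacolato)diboron, CC1(C)OB(OC1(C)C)B1OC(C)(C)C(C)(C)O1 (boryl group of intermediate 3); potassium peroxymonosulfate, [K+].OOS(=O)(=O)[O-] (phenol oxygen of 4)
Why: Iridium-catalysed arene C–H borylation is sterically controlled, so only C5, the one ring C–H without an ortho substituent, should react (alkyl C–H and C–Br are spared), and the peroxymonosulfate then converts C–B into C–OH in the same flask by 1,2-aryl migration.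

Step 3
Reactants: 5 1-iodo-4-isopropoxybenzene; 6 ethyl propiolate
Product: 7 ethyl 3-(4-isopropoxyphenyl)prop-2-ynoate
Conditions: PdCl2(PPh3)2 (2 mol %), CuI (4 mol %), K2CO3, THF, 65 °C
Reagents that add atoms: none
Why: Sonogashira coupling of an aryl iodide with a terminal alkyne, run with an inorganic base because amines add to the propiolate.

Step 4
Reactants: 4 4-bromo-3,5-diisopropoxyphenol; 7 ethyl 3-(4-isopropoxyphenyl)prop-2-ynoate
Product: 8 ethyl (Z)-3-(4-bromo-3,5-diisopropoxyphenoxy)-3-(4-isopropoxyphenyl)prop-2-enoate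
Conditions: K2CO3 (0.5 equiv), DMF, 90 °C
Reagents that add atoms: none
Why: Oxa-Michael addition of the phenoxide to the ynoate, in which anti addition places aryloxy and ester groups cis (Z); any E isomer can be carried on because the later acidic ring closure equilibrates the geometry.

Step 5
Reactants: 8 ethyl (Z)-3-(4-bromo-3,5-diisopropoxyphenoxy)-3-(4-isopropoxyphenyl)prop-2-enoate
Product: 9 (Z)-3-(4-bromo-3,5-diisopropoxyphenoxy)-3-(4-isopropoxyphenyl)prop-2-enoic acid
Conditions: LiOH, THF/H2O, 50 °C; then 1 M HCl, 0 °C, to pH 3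
Reagents that add atoms: lithium hydroxide, [Li+].[OH-]
Why: Ester saponification, which β-aryloxycinnamates tolerate, with cold acidification so that the enol ether is not hydrolysed.

Step 6
Reactants: 10 2',6'-dihydroxy-4'-methoxyacetophenone
Product: 11 2'-hydroxy-6'-isopropoxy-4'-methoxyacetophenone
Conditions: 2-bromopropane (1.2 equiv), K2CO3, DMF, 50 °C
Reagents that add atoms: 2-bromopropane, CC(C)Br
Why: Williamson mono-alkylation of a symmetric diphenol, which should stop after one ether because the remaining hydroxyl is held by a hydrogen bond to the ketone.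

Step 7
Reactants: 11 2'-hydroxy-6'-isopropoxy-4'-methoxyacetophenone; 12 3-bromo-4-isopropoxybenzaldehyde
Product: 13 (E)-3-(3-bromo-4-isopropoxyphenyl)-1-(2-hydroxy-6-isopropoxy-4-methoxyphenyl)prop-2-en-1-one
Conditions: KOH (50% aq.), EtOH, rt
Reagents that add atoms: none
Why: Claisen–Schmidt condensation of the acetophenone enolate with a non-enolisable aldehyde, dehydration giving the conjugated E-enone.

Step 8
Reactants: 13 (E)-3-(3-bromo-4-isopropoxyphenyl)-1-(2-hydroxy-6-isopropoxy-4-methoxyphenyl)prop-2-en-1-one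
Product: 14 2-(3-bromo-4-isopropoxyphenyl)-5-isopropoxy-7-methoxy-4H-chromen-4-one
Conditions: I2 (10 mol %), DMSO, 120 °C
Reagents that add atoms: none
Why: Iodine/DMSO oxidative cyclisation of a 2'-hydroxychalcone, in which the phenol oxygen closes onto the enone β-carbon and catalytic iodine, regenerated by DMSO, removes the hydrogens at C2 and C3.

Step 9
Reactants: 14 2-(3-bromo-4-isopropoxyphenyl)-5-isopropoxy-7-methoxy-4H-chromen-4-one
Product: 15 5-isopropoxy-2-[4-isopropoxy-3-(4,4,5,5-tetramethyl-1,3,2-dioxaborolan-2-yl)phenyl]-7-methoxy-4H-chromen-4-one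
Conditions: B2pin2 (1.5 equiv), Pd(dppf)Cl2 (5 mol %), KOAc, 1,4-dioxane, 90 °C
Reagents that add atoms: bis(pinacolato)diboron, CC1(C)OB(OC1(C)C)B1OC(C)(C)C(C)(C)O1
Why: Miyaura borylation of the aryl bromide, with the weak acetate base suppressing Suzuki homocoupling and leaving the pyranone and ethers untouched.

Step 10
Reactants: 9 (Z)-3-(4-bromo-3,5-diisopropoxyphenoxy)-3-(4-isopropoxyphenyl)prop-2-enoic acid; 15 5-isopropoxy-2-[4-isopropoxy-3-(4,4,5,5-tetramethyl-1,3,2-dioxaborolan-2-yl)phenyl]-7-methoxy-4H-chromen-4-one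
Product: 16 (Z)-3-{3,5-diisopropoxy-4-[2-isopropoxy-5-(5-isopropoxy-7-methoxy-4-oxo-4H-chromen-2-yl)phenyl]phenoxy}-3-(4-isopropoxyphenyl)prop-2-enoic acid
Conditions: Pd(OAc)2 (5 mol %), SPhos (10 mol %), K3PO4 (4 equiv), 1,4-dioxane/H2O, 90 °C; then 1 M HCl, 0 °C, to pH 3
Reagents that add atoms: none
Why: Suzuki–Miyaura coupling, in which the bulky electron-rich biarylphosphine SPhos (2-dicyclohexylphosphino-2',6'-dimethoxybiphenyl) permits oxidative addition into the di-ortho-alkoxy C–Br bond and formation of the tri-ortho-substituted biaryl, the carboxylate being a spectator.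

Step 11
Reactants: 16 (Z)-3-{3,5-diisopropoxy-4-[2-isopropoxy-5-(5-isopropoxy-7-methoxy-4-oxo-4H-chromen-2-yl)phenyl]phenoxy}-3-(4-isopropoxyphenyl)prop-2-enoic acid
Product: 18 5,7-diisopropoxy-2-(4-isopropoxyphenyl)-6-[2-isopropoxy-5-(5-isopropoxy-7-methoxy-4-oxo-4H-chromen-2-yl)phenyl]-4H-chromen-4-one, via mixed trifluoroacetic anhydride 17 (not isolated)
Conditions: (CF3CO)2O (3 equiv), CH2Cl2 (dilute), 0 °C to rt
Reagents that add atoms: trifluoroacetic anhydride, O=C(OC(=O)C(F)(F)F)C(F)(F)F (trifluoroacetyl group of intermediate 17 only)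
Why: Trifluoroacetic anhydride turns the acid into mixed anhydride 17, whose acyl carbon, an acylium equivalent, attacks the ring carbon ortho to the vinyl ether oxygen; loss of a proton and of trifluoroacetate restores aromaticity and leaves the 4-pyranone. The closest known reaction type is the intramolecular Friedel–Crafts acylation of 3-aryloxycinnamic acids to flavones, with the anhydride activation used for closing 2-aryloxybenzoic acids to xanthones. The one new ring, the pyranone of the apigenin unit, closes in a six-membered mode by electrophilic aromatic substitution with the acyl C=O exocyclic (6-exo-trig), and no stereocentre is formed. The 6-linked rather than 8-linked outcome needs no control, because the two candidate carbons are related by the mirror plane through the ether oxygen and the biaryl carbon, each being ortho to one isopropoxy group and para to the other. Chemoselectivity should follow from this ring being the only arene with three oxygen donors, the genkwanin rings being deactivated by their own carbonyl and the 4-isopropoxyphenyl ring being reachable only at a position meta to its donor. The Z geometry holds the acyl group next to the aryloxy ring, and any E acid should equilibrate under the acidic conditions through the oxocarbenium–ketene resonance form of the acyl cation.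

Step 12
Reactants: 18 5,7-diisopropoxy-2-(4-isopropoxyphenyl)-6-[2-isopropoxy-5-(5-isopropoxy-7-methoxy-4-oxo-4H-chromen-2-yl)phenyl]-4H-chromen-4-one
Product: 19 5,7-dihydroxy-6-[2-hydroxy-5-(5-hydroxy-7-methoxy-4-oxo-4H-chromen-2-yl)phenyl]-2-(4-hydroxyphenyl)-4H-chromen-4-one (CNP0277373.0)
Conditions: BCl3 (1 M in CH2Cl2, 12 equiv), CH2Cl2, −78 °C to rt; then H2O
Reagents that add atoms: none
Why: Lewis-acid dealkylation of aryl isopropyl ethers, in which boron binds the ether oxygen and the secondary alkyl group leaves as 2-chloropropane (the two ethers peri to a carbonyl going first through chelation), while the non-chelated methyl ether, unable to ionise, should remain.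

**Compound list**

1 | 2-bromoresorcinol (2-bromobenzene-1,3-diol) | Oc1cccc(O)c1Br | starting material
2 | 2-bromo-1,3-diisopropoxybenzene | CC(C)Oc1cccc(OC(C)C)c1Br | intermediate
3 | 2-(4-bromo-3,5-diisopropoxyphenyl)-4,4,5,5-tetramethyl-1,3,2-dioxaborolane | CC(C)Oc1cc(B2OC(C)(C)C(C)(C)O2)cc(OC(C)C)c1Br | intermediate
4 | 4-bromo-3,5-diisopropoxyphenol | CC(C)Oc1cc(O)cc(OC(C)C)c1Br | intermediate
5 | 1-iodo-4-isopropoxybenzene | CC(C)Oc1ccc(I)cc1 | starting material
6 | ethyl propiolate | C#CC(=O)OCC | starting material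
7 | ethyl 3-(4-isopropoxyphenyl)prop-2-ynoate | CCOC(=O)C#Cc1ccc(OC(C)C)cc1 | intermediate
8 | ethyl (Z)-3-(4-bromo-3,5-diisopropoxyphenoxy)-3-(4-isopropoxyphenyl)prop-2-enoate | CCOC(=O)/C=C(\Oc1cc(OC(C)C)c(Br)c(OC(C)C)c1)c1ccc(OC(C)C)cc1 | intermediate
9 | (Z)-3-(4-bromo-3,5-diisopropoxyphenoxy)-3-(4-isopropoxyphenyl)prop-2-enoic acid | OC(=O)/C=C(\Oc1cc(OC(C)C)c(Br)c(OC(C)C)c1)c1ccc(OC(C)C)cc1 | intermediate
10 | 2',6'-dihydroxy-4'-methoxyacetophenone | CC(=O)c1c(O)cc(OC)cc1O | starting material
11 | 2'-hydroxy-6'-isopropoxy-4'-methoxyacetophenone | CC(=O)c1c(O)cc(OC)cc1OC(C)C | intermediate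
12 | 3-bromo-4-isopropoxybenzaldehyde | CC(C)Oc1ccc(C=O)cc1Br | starting material
13 | (E)-3-(3-bromo-4-isopropoxyphenyl)-1-(2-hydroxy-6-isopropoxy-4-methoxyphenyl)prop-2-en-1-one | COc1cc(O)c(C(=O)/C=C/c2ccc(OC(C)C)c(Br)c2)c(OC(C)C)c1 | intermediate
14 | 2-(3-bromo-4-isopropoxyphenyl)-5-isopropoxy-7-methoxy-4H-chromen-4-one | COc1cc(OC(C)C)c2c(=O)cc(-c3ccc(OC(C)C)c(Br)c3)oc2c1 | intermediate
15 | 5-isopropoxy-2-[4-isopropoxy-3-(4,4,5,5-tetramethyl-1,3,2-dioxaborolan-2-yl)phenyl]-7-methoxy-4H-chromen-4-one | COc1cc(OC(C)C)c2c(=O)cc(-c3ccc(OC(C)C)c(B4OC(C)(C)C(C)(C)O4)c3)oc2c1 | intermediate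
16 | (Z)-3-{3,5-diisopropoxy-4-[2-isopropoxy-5-(5-isopropoxy-7-methoxy-4-oxo-4H-chromen-2-yl)phenyl]phenoxy}-3-(4-isopropoxyphenyl)prop-2-enoic acid | OC(=O)/C=C(\Oc1cc(OC(C)C)c(-c2cc(-c3cc(=O)c4c(OC(C)C)cc(OC)cc4o3)ccc2OC(C)C)c(OC(C)C)c1)c1ccc(OC(C)C)cc1 | intermediate
17 | mixed anhydride of acid 16 with trifluoroacetic acid | O=C(OC(=O)C(F)(F)F)/C=C(\Oc1cc(OC(C)C)c(-c2cc(-c3cc(=O)c4c(OC(C)C)cc(OC)cc4o3)ccc2OC(C)C)c(OC(C)C)c1)c1ccc(OC(C)C)cc1 | intermediate
18 | 5,7-diisopropoxy-2-(4-isopropoxyphenyl)-6-[2-isopropoxy-5-(5-isopropoxy-7-methoxy-4-oxo-4H-chromen-2-yl)phenyl]-4H-chromen-4-one | COc1cc(OC(C)C)c2c(=O)cc(-c3ccc(OC(C)C)c(-c4c(OC(C)C)cc5oc(-c6ccc(OC(C)C)cc6)cc(=O)c5c4OC(C)C)c3)oc2c1 | intermediate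
19 | 5,7-dihydroxy-6-[2-hydroxy-5-(5-hydroxy-7-methoxy-4-oxo-4H-chromen-2-yl)phenyl]-2-(4-hydroxyphenyl)-4H-chromen-4-one (CNP0277373.0) | COc1cc(O)c2c(=O)cc(-c3ccc(O)c(-c4c(O)cc5oc(-c6ccc(O)cc6)cc(=O)c5c4O)c3)oc2c1 | target

**Count and risks**

Total step count: 12. Longest linear sequence: 7 steps (steps 6, 7, 8, 9, 10, 11, 12; the branch through steps 1, 2, 4, 5 is equally long).

Steps most likely to fail:

Step 10. Oxidative addition of palladium into the C–Br bond, shielded by two ortho isopropoxy groups on an electron-rich ring, may be slower than protodeboronation of boronate 15, and the acrylate carboxylate may bind the metal. The fallback sets out from acid 9 and changes the order of events. The pyranone is closed first with trifluoroacetic anhydride in CH2Cl2, the same symmetry argument applying, to give 6-bromo-5,7-diisopropoxy-2-(4-isopropoxyphenyl)-4H-chromen-4-one F1. This neutral bromide, which no longer carries an acrylate or a carboxylate, is then joined to boronate 15 by Suzuki–Miyaura coupling (Pd(OAc)2, SPhos, K3PO4, dioxane/H2O), the union of a 6-haloflavone ether with a flavone 3'-boronate being a known way to this biflavone skeleton. The fallback comes back to the route at 18.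

Step 11. The acyl cation equivalent is strongly stabilised by the aryloxy donor and may be too weak an electrophile, an E acid may fail to equilibrate, or intermolecular acylation and ring trifluoroacetylation may compete. The fallback sets out from phenol 4 and boronate 15 and closes the pyranone at O1–C2 instead. Suzuki–Miyaura coupling of the two (Pd(OAc)2, SPhos, K3PO4) should give 2-[3-(4-hydroxy-2,6-diisopropoxyphenyl)-4-isopropoxyphenyl]-5-isopropoxy-7-methoxy-4H-chromen-4-one F2. N-Iodosuccinimide in CH2Cl2 at 0 °C iodinates one of the two equivalent carbons ortho to the hydroxyl to give 2-[3-(4-hydroxy-3-iodo-2,6-diisopropoxyphenyl)-4-isopropoxyphenyl]-5-isopropoxy-7-methoxy-4H-chromen-4-one F3. Carbonylative Sonogashira coupling with 1-ethynyl-4-isopropoxybenzene under carbon monoxide (PdCl2(PPh3)2, Et2NH) then forms 2-[3-{4-hydroxy-2,6-diisopropoxy-3-[3-(4-isopropoxyphenyl)prop-2-ynoyl]phenyl}-4-isopropoxyphenyl]-5-isopropoxy-7-methoxy-4H-chromen-4-one F4, which is not isolated and closes in the flask by 6-endo-dig oxa-Michael addition. The fallback comes back to the route at 18.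

Step 4. Conjugate addition to an ynoate deactivated by its para-alkoxyaryl donor may be slow, and at the temperature needed base-induced oligomerisation or hydrolysis of the ynoate may consume it. The fallback sets out from ynoate 7 and replaces addition to the triple bond by a vinylic substitution. Hydrochlorination with LiCl in acetic acid at 100 °C (anti addition) should give ethyl (Z)-3-chloro-3-(4-isopropoxyphenyl)prop-2-enoate F5, which does not oligomerise under base. Phenol 4 with K2CO3 in DMF at 60 °C then displaces chloride by addition–elimination with retention of geometry. The fallback comes back to the route at 8.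

**Further compounds**

F1 | step 10 | 6-bromo-5,7-diisopropoxy-2-(4-isopropoxyphenyl)-4H-chromen-4-one | CC(C)Oc1ccc(-c2cc(=O)c3c(OC(C)C)c(Br)c(OC(C)C)cc3o2)cc1
F2 | step 11 | 2-[3-(4-hydroxy-2,6-diisopropoxyphenyl)-4-isopropoxyphenyl]-5-isopropoxy-7-methoxy-4H-chromen-4-one | COc1cc(OC(C)C)c2c(=O)cc(-c3ccc(OC(C)C)c(-c4c(OC(C)C)cc(O)cc4OC(C)C)c3)oc2c1
F3 | step 11 | 2-[3-(4-hydroxy-3-iodo-2,6-diisopropoxyphenyl)-4-isopropoxyphenyl]-5-isopropoxy-7-methoxy-4H-chromen-4-one | COc1cc(OC(C)C)c2c(=O)cc(-c3ccc(OC(C)C)c(-c4c(OC(C)C)cc(O)c(I)c4OC(C)C)c3)oc2c1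
F4 | step 11 | 2-[3-{4-hydroxy-2,6-diisopropoxy-3-[3-(4-isopropoxyphenyl)prop-2-ynoyl]phenyl}-4-isopropoxyphenyl]-5-isopropoxy-7-methoxy-4H-chromen-4-one | COc1cc(OC(C)C)c2c(=O)cc(-c3ccc(OC(C)C)c(-c4c(OC(C)C)cc(O)c(C(=O)C#Cc5ccc(OC(C)C)cc5)c4OC(C)C)c3)oc2c1
F5 | step 4 | ethyl (Z)-3-chloro-3-(4-isopropoxyphenyl)prop-2-enoate | CCOC(=O)/C=C(\Cl)c1ccc(OC(C)C)cc1
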